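The C7–C8 bond is cut between the benzylic carbinol carbon on the 4-alkoxy-3,5-dimethoxyphenyl ring (ring A) and the methine that carries the 2,6-dimethoxy-4-propylphenoxy oxygen (ring B) and the C9 hydroxymethyl group. This C7(OH)–C8(OAr)–C9 array is a syn β-hydroxy-α-aryloxy acyl unit in disguise, so an Evans boron aldol joins both halves and sets both stereocentres in one operation. Its precursors are an (S)-benzyloxazolidinone aryloxyacetyl imide (allyl as latent hydroxypropyl) and a syringaldehyde-derived aryloxymalonate (latent glycerol ether). A single telescoped hydroboration–hydride reduction–oxidation then unveils all four primary alcohols.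

Key step: step 3

Assumption: compounds 1, 2, 4 and 5 are bought. In the boron-bearing species 10 and 11 (and F5, F6) the hydroxyl groups are drawn free, although in the flask they are partly held as B–O or Li–O species that the aqueous work-up releases.

Step 1
Reactants: 1 4-allyl-2,6-dimethoxyphenol (methoxyeugenol); 2 (S)-4-benzyl-3-(2-chloroacetyl)oxazolidin-2-one
Product: 3 (S)-3-[2-(4-allyl-2,6-dimethoxyphenoxy)acetyl]-4-benzyloxazolidin-2-one
Conditions: K2CO3, NaI (cat.), acetone, rt → 40 °C
Reagents that add atoms: none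
Why: Williamson O-alkylation (SN2) of the phenoxide at the primary α-halo imide carbon, with in situ Finkelstein activation by iodide so that substitution should outrun acyl transfer; the auxiliary stereocentre is not involved.

Step 2
Reactants: 4 syringaldehyde (4-hydroxy-3,5-dimethoxybenzaldehyde); 5 diethyl bromomalonate
Product: 6 diethyl 2-(4-formyl-2,6-dimethoxyphenoxy)malonate
Conditions: K2CO3, DMF, rt → 50 °C
Reagents that add atoms: none
Why: Williamson-type SN2 of the phenoxide on the doubly activated secondary bromide; both ortho positions and the para position of the phenoxide are substituted, so ring bromination has no outlet, and the single malonate C–H cannot undergo Knoevenagel condensation with the aldehyde.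

Step 3
Reactants: 3 (S)-3-[2-(4-allyl-2,6-dimethoxyphenoxy)acetyl]-4-benzyloxazolidin-2-one; 6 diethyl 2-(4-formyl-2,6-dimethoxyphenoxy)malonate
Product: 9 diethyl 2-{4-[(1R,2S)-2-(4-allyl-2,6-dimethoxyphenoxy)-3-[(S)-4-benzyl-2-oxooxazolidin-3-yl]-1-hydroxy-3-oxopropyl]-2,6-dimethoxyphenoxy}malonate (syn aldol adduct), via (Z)-dibutylboron enolate 7 (not isolated), via dibutylboron aldolate 8 (not isolated)
Conditions: 3, Bu2BOTf (1.05 equiv), iPr2NEt, CH2Cl2, −78 → 0 °C; then 6, −78 → 0 °C; then pH 7 buffer, MeOH, 30% H2O2, 0 °C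
Reagents that add atoms: none
Why: Soft enolisation of imide 3 with Bu2BOTf/iPr2NEt should give only the (Z)-boron enolate 7, which adds to the formyl carbon of 6 through a closed chair Zimmerman–Traxler transition state with the oxazolidinone carbonyl turned away from the enolate oxygen (dipole-minimised) and the C4 benzyl group screening one enolate face. The closest known reaction is the Evans syn glycolate aldol of α-aryloxyacetyl oxazolidinones with electron-rich benzaldehydes. No ring of the product is closed; the six-membered boron chelate exists only in the transition state. The (Z)-geometry fixes the syn relation of C7–OH and C8–OAr (the threo series of the 8-O-4′ skeleton) and the (S)-benzyl auxiliary fixes the absolute sense, so C7 is formed R and C8 is formed with the arrangement that becomes R once the acyl carbon is reduced to CH2OH (its descriptor is S while the imide is present). The step needs Evans-syn over non-Evans-syn and anti selectivity, secured by the short B–O bonds and the auxiliary, and chemoselectivity against the acidic malonate C–H of 6, secured by preforming 7 with at most 1.05 equiv of Bu2BOTf before 6 is added at −78 °C so that no free boron Lewis acid/amine pair remains to enolise the malonate. The terminal alkene and the esters are inert, and the buffered peroxide work-up should cleave only the B–O and B–C bonds of the dibutylboryl group.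

Step 4
Reactants: 9 syn aldol adduct
Product: 12 (1R,2R)-1-[4-(1,3-dihydroxypropan-2-yloxy)-3,5-dimethoxyphenyl]-2-[4-(3-hydroxypropyl)-2,6-dimethoxyphenoxy]propane-1,3-diol (target), via B-alkyl-9-BBN imide diester 10 (not isolated), via B-alkyl-9-BBN tetraol 11 (not isolated)
Conditions: 9-BBN (2.5 equiv), THF, 0 °C → rt; then LiBH4 (excess), MeOH, 0 °C → rt; then aq NaOH, 30% H2O2, 0 °C → rt
Reagents that add atoms: hydrogen peroxide, OO
Why: Anti-Markovnikov hydroboration of the terminal alkene by 9-BBN is chemoselective over imide and esters; LiBH4 then reductively cleaves the exocyclic imide carbonyl to the C9 alcohol and reduces both malonate esters (B-alkyl- and B-alkoxy-9-BBN species are known to accelerate LiBH4 ester reduction, MeOH keeps the malonate protonated), and alkaline peroxide oxidises the C–B bond with retention only after every acyl group is gone, so neither peroxide cleavage to acids nor retro-aldol can occur and C7 and C8 stay untouched.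

Compound list
1 | 4-allyl-2,6-dimethoxyphenol (methoxyeugenol) | C=CCc1cc(OC)c(O)c(OC)c1 | starting material
2 | (S)-4-benzyl-3-(2-chloroacetyl)oxazolidin-2-one | O=C(CCl)N1C(=O)OC[C@@H]1Cc1ccccc1 | starting material
3 | (S)-3-[2-(4-allyl-2,6-dimethoxyphenoxy)acetyl]-4-benzyloxazolidin-2-one | C=CCc1cc(OC)c(OCC(=O)N2C(=O)OC[C@@H]2Cc2ccccc2)c(OC)c1 | intermediate
4 | syringaldehyde (4-hydroxy-3,5-dimethoxybenzaldehyde) | COc1cc(C=O)cc(OC)c1O | starting material
5 | diethyl bromomalonate | CCOC(=O)C(Br)C(=O)OCC | starting material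
6 | diethyl 2-(4-formyl-2,6-dimethoxyphenoxy)malonate | CCOC(=O)C(Oc1c(OC)cc(C=O)cc1OC)C(=O)OCC | intermediate
7 | (Z)-dibutylboron enolate of 3 (OBBu2 and aryloxy cis) | C=CCc1cc(OC)c(O/C=C(\OB(CCCC)CCCC)N2C(=O)OC[C@@H]2Cc2ccccc2)c(OC)c1 | intermediate
8 | dibutylboron aldolate of 9 (C7–O–BBu2) | CCOC(=O)C(Oc1c(OC)cc(cc1OC)[C@@H](OB(CCCC)CCCC)[C@H](Oc1c(OC)cc(CC=C)cc1OC)C(=O)N1C(=O)OC[C@@H]1Cc1ccccc1)C(=O)OCC | intermediate
9 | diethyl 2-{4-[(1R,2S)-2-(4-allyl-2,6-dimethoxyphenoxy)-3-[(S)-4-benzyl-2-oxooxazolidin-3-yl]-1-hydroxy-3-oxopropyl]-2,6-dimethoxyphenoxy}malonate | CCOC(=O)C(Oc1c(OC)cc(cc1OC)[C@@H](O)[C@H](Oc1c(OC)cc(CC=C)cc1OC)C(=O)N1C(=O)OC[C@@H]1Cc1ccccc1)C(=O)OCC | intermediate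
10 | 9 with the allyl group converted to 3-(9-borabicyclo[3.3.1]nonan-9-yl)propyl | CCOC(=O)C(Oc1c(OC)cc(cc1OC)[C@@H](O)[C@H](Oc1c(OC)cc(CCCB2C3CCCC2CCC3)cc1OC)C(=O)N1C(=O)OC[C@@H]1Cc1ccccc1)C(=O)OCC | intermediate
11 | (1R,2R)-2-{4-[3-(9-borabicyclo[3.3.1]nonan-9-yl)propyl]-2,6-dimethoxyphenoxy}-1-[4-(1,3-dihydroxypropan-2-yloxy)-3,5-dimethoxyphenyl]propane-1,3-diol | COc1cc([C@@H](O)[C@@H](CO)Oc2c(OC)cc(CCCB3C4CCCC3CCC4)cc2OC)cc(OC)c1OC(CO)CO | intermediate
12 | (1R,2R)-1-[4-(1,3-dihydroxypropan-2-yloxy)-3,5-dimethoxyphenyl]-2-[4-(3-hydroxypropyl)-2,6-dimethoxyphenoxy]propane-1,3-diol (7R,8R, threo) | COc1cc([C@@H](O)[C@@H](CO)Oc2c(OC)cc(CCCO)cc2OC)cc(OC)c1OC(CO)CO | target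

Total step count: 4. Longest linear sequence: 3 steps (step 1 or step 2, then steps 3 and 4).

Steps most likely to fail

Step 4. The malonate reduction may stall through enolisation, hydride may attack the ring carbonyl of the auxiliary instead of the exocyclic one, or the very polar product may be lost on separation from boron residues. The fallback sets out from 9 and separates the events. LiBH4 in THF/MeOH alone should reduce the imide and both esters to the allyl tetraol F1, which is purified with recovery of the auxiliary. Hydroboration of F1 with excess 9-BBN in THF then gives 11, where the fallback comes back to the route, and alkaline peroxide oxidation gives 12.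

Step 3. The acidic malonate C–H of 6 may quench or compete with the boron enolate, and slow addition to the electron-rich carbonyl may erode diastereocontrol. The fallback sets out from 4 and replaces the malonate by a ketal-protected glycerol that has no acidic C–H. Mitsunobu etherification of 4 with commercial 2,2-dimethyl-1,3-dioxan-5-ol (PPh3, DIAD, THF) should give the acetonide aldehyde F2. Addition of enolate 7 to F2 gives the boron aldolate F3 and, after the same buffered peroxide work-up, the syn aldol adduct F4. The same 9-BBN / LiBH4 / NaOH–H2O2 sequence passes through the alkylborane imide F5 and the alkylborane diol F6 to the acetonide triol F7. Aqueous acetic acid at rt then removes the acetonide and the fallback comes back to the route at 12.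

Step 2. The hindered, stabilised phenoxide may attack bromine instead of carbon (halogen-philic debromination of the malonate), so that O-alkylation does not proceed. The fallback sets out from 4 and forms the same C–O bond without any SN2 event: Rh2(OAc)4-catalysed decomposition of diethyl diazomalonate in CH2Cl2 at reflux and insertion of the carbenoid into the phenol O–H should give 6 directly, where it comes back to the route.

Further compounds
F1 | step 4 | (1R,2R)-2-(4-allyl-2,6-dimethoxyphenoxy)-1-[4-(1,3-dihydroxypropan-2-yloxy)-3,5-dimethoxyphenyl]propane-1,3-diol | COc1cc([C@@H](O)[C@@H](CO)Oc2c(OC)cc(CC=C)cc2OC)cc(OC)c1OC(CO)CO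
F2 | step 3 | 4-[(2,2-dimethyl-1,3-dioxan-5-yl)oxy]-3,5-dimethoxybenzaldehyde | COc1cc(C=O)cc(OC)c1OC1COC(C)(C)OC1
F3 | step 3 | dibutylboron aldolate of F4 | COc1cc(cc(OC)c1OC1COC(C)(C)OC1)[C@@H](OB(CCCC)CCCC)[C@H](Oc1c(OC)cc(CC=C)cc1OC)C(=O)N1C(=O)OC[C@@H]1Cc1ccccc1
F4 | step 3 | (S)-3-[(2S,3R)-2-(4-allyl-2,6-dimethoxyphenoxy)-3-{4-[(2,2-dimethyl-1,3-dioxan-5-yl)oxy]-3,5-dimethoxyphenyl}-3-hydroxypropanoyl]-4-benzyloxazolidin-2-one | COc1cc(cc(OC)c1OC1COC(C)(C)OC1)[C@@H](O)[C@H](Oc1c(OC)cc(CC=C)cc1OC)C(=O)N1C(=O)OC[C@@H]1Cc1ccccc1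
F5 | step 3 | F4 with the allyl group converted to 3-(9-borabicyclo[3.3.1]nonan-9-yl)propyl | COc1cc(cc(OC)c1OC1COC(C)(C)OC1)[C@@H](O)[C@H](Oc1c(OC)cc(CCCB2C3CCCC2CCC3)cc1OC)C(=O)N1C(=O)OC[C@@H]1Cc1ccccc1
F6 | step 3 | (1R,2R)-2-{4-[3-(9-borabicyclo[3.3.1]nonan-9-yl)propyl]-2,6-dimethoxyphenoxy}-1-{4-[(2,2-dimethyl-1,3-dioxan-5-yl)oxy]-3,5-dimethoxyphenyl}propane-1,3-diol | COc1cc(cc(OC)c1OC1COC(C)(C)OC1)[C@@H](O)[C@@H](CO)Oc1c(OC)cc(CCCB2C3CCCC2CCC3)cc1OC
F7 | step 3 | (1R,2R)-1-{4-[(2,2-dimethyl-1,3-dioxan-5-yl)oxy]-3,5-dimethoxyphenyl}-2-[4-(3-hydroxypropyl)-2,6-dimethoxyphenoxy]propane-1,3-diol | COc1cc(cc(OC)c1OC1COC(C)(C)OC1)[C@@H](O)[C@@H](CO)Oc1c(OC)cc(CCCO)cc1OC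
F0 | step 2 | none | none
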